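**Plan**
- Retrosynthesis: after the O6–benzyl and O5–methyl bonds, ring A is removed as a whole by cutting C8–C8a and C4a–C5 (flavanone numbering).
- This works because ring A (C4a, C5, C6, C7, C8, C8a) carries three contiguous, differently substituted oxygens at C5, C6 and C7, which map onto a 1,1,2,3-tetraoxygenated butadiene (C5–C8). The remaining C4a–C8a bond is the enone double bond of a 2-aryl-2,3-dihydropyran-4-one (ring C) that already contains C2.
- Ring C is cut at C2–C3 and O1–C8a (veratraldehyde plus Danishefsky's diene). The ring A diene is traced to methyl acetoacetate and benzyl alcohol.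
- Forward: ring C is built first (step 1) and activated at C4a by iodination and sulfonylation (steps 2–3). The diene is made in steps 4–7, ring A is annulated in step 8, and O5 methylation and O6 debenzylation finish the route (steps 9–10).
- Stereochemistry: the only stereocentre, C2 (S), is set in step 1 by the (S)-BINOL/Ti(OiPr)4 catalyst. No later step touches C2, and soluble bases are avoided so that ring C cannot open by retro-oxa-Michael reaction.

Key step: step 8

Assumption: the (S)-BINOL/Ti(OiPr)4 catalyst is taken to direct the diene to the Si face of the aryl aldehyde, as it does with other carbon nucleophiles, which gives S at C2 (to be confirmed on 4); enol ether 11 and diene 12 are drawn as single geometric isomers, although either isomer serves because these carbons end up in the arene.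

**Step 1**
Reactants: 1 3,4-dimethoxybenzaldehyde; 2 Danishefsky's diene
Product: 4 (S)-2-(3,4-dimethoxyphenyl)-2,3-dihydro-4H-pyran-4-one, via silylated Mukaiyama aldol adduct 3 (not isolated)
Conditions: (S)-BINOL (20 mol %), Ti(OiPr)4 (10 mol %), TFA (cat.), 4 Å MS, Et2O, −20 °C; then TFA, CH2Cl2, 0 °C
Reagents that add atoms: none
Why: Enantioselective BINOL–titanium-catalysed Mukaiyama aldol addition of the silyloxydiene (the stepwise form of the hetero-Diels–Alder reaction), in which the chiral Lewis acid exposes the Si face of the aldehyde and so sets C2 as S, followed by acid-induced oxa-Michael ring closure with loss of methanol.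

**Step 2**
Reactants: 4 (S)-2-(3,4-dimethoxyphenyl)-2,3-dihydro-4H-pyran-4-one
Product: 5 (S)-2-(3,4-dimethoxyphenyl)-5-iodo-2,3-dihydro-4H-pyran-4-one
Conditions: I2 (2 equiv), pyridine (3 equiv), CH2Cl2, 0 °C → rt
Reagents that add atoms: iodine, II
Why: α-Iodination of an enone with iodine/pyridine (addition–elimination at the nucleophilic α-carbon of the vinylogous ester), which should leave the veratryl ring and C2 untouched.

**Step 3**
Reactants: 5 (S)-2-(3,4-dimethoxyphenyl)-5-iodo-2,3-dihydro-4H-pyran-4-one
Product: 6 (S)-2-(3,4-dimethoxyphenyl)-5-(phenylsulfonyl)-2,3-dihydro-4H-pyran-4-one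
Conditions: PhSO2Na (1.5 equiv), CuI (20 mol %), 1,10-phenanthroline (20 mol %), DMSO, 70 °C
Reagents that add atoms: sodium benzenesulfinate, [Na+].[O-]S(=O)c1ccccc1
Why: Ullmann-type copper-catalysed C–S coupling of an alkenyl iodide with a sulfinate salt, run without added base or a primary or secondary amine ligand because the β-alkoxy enone is sensitive to amines at the carbon next to O1 and to base at C3.

**Step 4**
Reactants: 7 methyl acetoacetate
Product: 8 methyl 2-diazo-3-oxobutanoate
Conditions: p-ABSA, Et3N, MeCN, 0 °C → rt
Reagents that add atoms: 4-acetamidobenzenesulfonyl azide (p-ABSA), CC(=O)Nc1ccc(cc1)S(=O)(=O)N=[N+]=[N-]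
Why: Regitz diazo transfer to the doubly activated methylene group of a β-keto ester.

**Step 5**
Reactants: 8 methyl 2-diazo-3-oxobutanoate; 9 benzyl alcohol
Product: 10 methyl 2-(benzyloxy)-3-oxobutanoate
Conditions: Rh2(OAc)4 (1 mol %), 9 (1.5 equiv), CH2Cl2, rt, slow addition of 8
Reagents that add atoms: none
Why: Rhodium-carbenoid O–H insertion, in which the carbenoid from the diazo keto ester is trapped by the alcohol faster than it rearranges or dimerises, placing the future C6 oxygen as its benzyl ether.

**Step 6**
Reactants: 10 methyl 2-(benzyloxy)-3-oxobutanoate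
Product: 11 methyl (Z)-2-(benzyloxy)-3-methoxybut-2-enoate
Conditions: HC(OMe)3 (neat, 3 equiv), H2SO4 (cat.), rt; then bulb-to-bulb distillation
Reagents that add atoms: trimethyl orthoformate, COC(OC)OC
Why: Acid-catalysed enol ether formation from a β-keto ester and an orthoformate (ketalisation, then loss of methanol into conjugation), which avoids the C-methylation that basic alkylation would risk.

**Step 7**
Reactants: 11 methyl (Z)-2-(benzyloxy)-3-methoxybut-2-enoate
Product: 12 (1E)-2-(benzyloxy)-1,3-dimethoxy-1-(trimethylsilyloxy)buta-1,3-diene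
Conditions: LDA (1.1 equiv, commercial solution), THF, −78 °C; then TMSCl, −78 °C → rt; filtered under argon and used without chromatography
Reagents that add atoms: chlorotrimethylsilane, C[Si](C)(C)Cl
Why: Kinetic γ-deprotonation of the β-alkoxy enoate (no α-hydrogen is present) gives the extended dienolate, which is silylated on oxygen to the Brassard-type vinylogous silyl ketene acetal.

**Step 8**
Reactants: 6 (S)-2-(3,4-dimethoxyphenyl)-5-(phenylsulfonyl)-2,3-dihydro-4H-pyran-4-one; 12 (1E)-2-(benzyloxy)-1,3-dimethoxy-1-(trimethylsilyloxy)buta-1,3-diene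
Product: 14 (S)-6-(benzyloxy)-5-hydroxy-7,3',4'-trimethoxyflavanone, via cis-fused cycloadduct 13 (not isolated)
Conditions: 12 (2.5 equiv), toluene, 0 °C → rt (60 °C if slow); then TFA (cat.), CH2Cl2, 0 °C; dilute HCl work-up
Reagents that add atoms: none
Why: The unsubstituted terminus of 12, its most nucleophilic carbon, attacks the pyranone carbon next to O1 (future C8a), which is β to both ketone and sulfone, and the ketene-acetal carbon then closes onto the sulfone-bearing carbon (future C4a) in a concerted but strongly asynchronous [4+2] cycloaddition to give 13; acid then ionises the C5 mixed ketal, a proton is lost from C8, benzenesulfinic acid leaves across C4a–C8a in an aromatisation-driven elimination, and the aryl silyl ether is hydrolysed on work-up. The closest known reaction type is the Diels–Alder/eliminative aromatisation of Brassard-type 1,1,3-trioxygenated dienes with haloquinones and 3-activated chromones. Ring A is closed as a six-membered carbocycle by intermolecular [4+2] annulation onto the C4a=C8a bond of ring C, both new bonds (C8–C8a and C4a–C5) arising in the one operation. No lasting stereocentre is formed, since C4a, C5 and C8a of 13 all become sp2, so facial and endo/exo selectivity are immaterial and C2 is not a reacting centre. The one selectivity required is regiochemical (C8 to C8a, C5 to C4a), and it is secured by matching the strongly polarised diene with the doubly activated acceptor carbon. Neutral to mildly acidic conditions are kept throughout so that ring C cannot open by retro-oxa-Michael reaction and erode C2.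

**Step 9**
Reactants: 14 (S)-6-(benzyloxy)-5-hydroxy-7,3',4'-trimethoxyflavanone
Product: 15 (S)-6-(benzyloxy)-5,7,3',4'-tetramethoxyflavanone
Conditions: MeI (excess), Ag2O (2 equiv), CHCl3, 40 °C, dark
Reagents that add atoms: iodomethane, CI
Why: Purdie-type silver oxide methylation, the usual method for hydrogen-bonded peri-hydroxyls next to a carbonyl, in which silver-assisted SN2 at iodomethane needs no soluble base, so the C3 enolate that would open ring C and erase C2 should not form.

**Step 10**
Reactants: 15 (S)-6-(benzyloxy)-5,7,3',4'-tetramethoxyflavanone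
Product: 16 (S)-6-hydroxy-5,7,3',4'-tetramethoxyflavanone
Conditions: H2 (1 atm), 10% Pd/C, EtOAc, rt, stopped at full conversion
Reagents that add atoms: none
Why: Catalytic hydrogenolysis of an aryl benzyl ether under neutral conditions should be much faster than reduction of the aryl ketone or cleavage of the C2–O1 bond, freeing the C6 hydroxyl of the target.

**Compound list**
1 | 3,4-dimethoxybenzaldehyde (veratraldehyde) | COc1ccc(C=O)cc1OC | starting material
2 | Danishefsky's diene, (E)-1-methoxy-3-(trimethylsilyloxy)buta-1,3-diene | CO/C=C/C(=C)O[Si](C)(C)C | starting material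
3 | (S,E)-5-(3,4-dimethoxyphenyl)-1-methoxy-5-(trimethylsilyloxy)pent-1-en-3-one | CO/C=C/C(=O)C[C@H](O[Si](C)(C)C)c1ccc(OC)c(OC)c1 | intermediate
4 | (S)-2-(3,4-dimethoxyphenyl)-2,3-dihydro-4H-pyran-4-one | COc1ccc([C@@H]2CC(=O)C=CO2)cc1OC | intermediate
5 | (S)-2-(3,4-dimethoxyphenyl)-5-iodo-2,3-dihydro-4H-pyran-4-one | COc1ccc([C@@H]2CC(=O)C(I)=CO2)cc1OC | intermediate
6 | (S)-2-(3,4-dimethoxyphenyl)-5-(phenylsulfonyl)-2,3-dihydro-4H-pyran-4-one | COc1ccc([C@@H]2CC(=O)C(S(=O)(=O)c3ccccc3)=CO2)cc1OC | intermediate
7 | methyl acetoacetate | COC(=O)CC(C)=O | starting material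
8 | methyl 2-diazo-3-oxobutanoate | COC(=O)C(=[N+]=[N-])C(C)=O | intermediate
9 | benzyl alcohol | OCc1ccccc1 | starting material
10 | methyl 2-(benzyloxy)-3-oxobutanoate (racemic) | COC(=O)C(OCc1ccccc1)C(C)=O | intermediate
11 | methyl (Z)-2-(benzyloxy)-3-methoxybut-2-enoate | COC(=O)/C(OCc1ccccc1)=C(\C)OC | intermediate
12 | (1E)-2-(benzyloxy)-1,3-dimethoxy-1-(trimethylsilyloxy)buta-1,3-diene | C=C(OC)/C(OCc1ccccc1)=C(/OC)O[Si](C)(C)C | intermediate
13 | (2S)-6-(benzyloxy)-2-(3,4-dimethoxyphenyl)-5,7-dimethoxy-4a-(phenylsulfonyl)-5-(trimethylsilyloxy)-2,3,4a,5,8,8a-hexahydro-4H-chromen-4-one (cis ring fusion, mixture at C4a, C5 and C8a) | COc1ccc([C@@H]2CC(=O)C3(S(=O)(=O)c4ccccc4)C(CC(OC)=C(OCc4ccccc4)C3(OC)O[Si](C)(C)C)O2)cc1OC | intermediate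
14 | (S)-6-(benzyloxy)-5-hydroxy-7,3',4'-trimethoxyflavanone, (2S)-6-(benzyloxy)-2-(3,4-dimethoxyphenyl)-5-hydroxy-7-methoxychroman-4-one | COc1ccc([C@@H]2CC(=O)c3c(cc(OC)c(OCc4ccccc4)c3O)O2)cc1OC | intermediate
15 | (S)-6-(benzyloxy)-5,7,3',4'-tetramethoxyflavanone, (2S)-6-(benzyloxy)-2-(3,4-dimethoxyphenyl)-5,7-dimethoxychroman-4-one | COc1ccc([C@@H]2CC(=O)c3c(cc(OC)c(OCc4ccccc4)c3OC)O2)cc1OC | intermediate
16 | (S)-6-hydroxy-5,7,3',4'-tetramethoxyflavanone, (2S)-2-(3,4-dimethoxyphenyl)-6-hydroxy-5,7-dimethoxychroman-4-one | COc1ccc([C@@H]2CC(=O)c3c(cc(OC)c(O)c3OC)O2)cc1OC | target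

**Step count**
Total: 10 steps. Longest linear sequence: 7 steps (steps 4, 5, 6, 7, 8, 9, 10); the ring C branch (steps 1–3) joins at step 8.

**Steps most likely to fail**

1. Step 8. Ring closure onto the hindered sulfone-bearing carbon may be slow, and the C4a sulfinate has no acidified β-hydrogen. It may therefore leave too slowly, so that aromatisation stalls or the 1,3-dicarbonyl adduct fragments by retro-Claisen cleavage on work-up. The fallback keeps the same disconnection with a sulfoxide as activating and leaving group; it sets out from 4 and returns at 14.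
   - 4 is sulfenylated at the enone α-carbon with PhSCl/pyridine (CH2Cl2, −78 → 0 °C; addition across the enol ether double bond, then loss of HCl) to give (S)-2-(3,4-dimethoxyphenyl)-5-(phenylthio)-2,3-dihydro-4H-pyran-4-one F1.
   - F1 is oxidised with one equivalent of mCPBA at −78 °C to (2S)-2-(3,4-dimethoxyphenyl)-5-(phenylsulfinyl)-2,3-dihydro-4H-pyran-4-one F2; either configuration at sulfur serves.
   - Cycloaddition of F2 with 12 in toluene (rt → 80 °C) would give the sulfinyl cycloadduct F3. Its C4a sulfinyl group and the cis C8a hydrogen should undergo thermal syn-elimination of benzenesulfenic acid without acid or base, which also draws the cycloaddition forward.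
   - The acid work-up of step 8 then removes methanol and the silyl group to give 14.

2. Step 9. The phenol is hydrogen-bonded to the C4 carbonyl and flanked by the benzyloxy group, so methylation may be incomplete, and forcing basic conditions would open ring C to the chalcone and erode C2. The fallback removes the chelating carbonyl for the duration of the alkylation; it sets out from 14 and returns at 15.
   - NaBH4 (MeOH/THF, 0 °C) reduces 14 to (2S,4S)-6-(benzyloxy)-2-(3,4-dimethoxyphenyl)-7-methoxychromane-4,5-diol F4. The 2,4-cis alcohol is expected to predominate, and its C4 epimer is equally serviceable.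
   - With no ketone, F4 has no retro-oxa-Michael pathway and a free phenol, so MeI/K2CO3 in acetone at rt can be used to give (2S,4S)-6-(benzyloxy)-2-(3,4-dimethoxyphenyl)-5,7-dimethoxychroman-4-ol F5.
   - Dess–Martin periodinane (NaHCO3, CH2Cl2) re-oxidises the benzylic alcohol of F5 to 15.

3. Step 3. Sulfinate may add at the carbon next to O1 (conjugate addition with ring opening), or the iodide may be lost reductively, instead of C–S coupling. The fallback installs the sulfone by C–H functionalisation rather than cross-coupling; it sets out from 4 and returns at 6, bypassing 5.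
   - 4 is treated with PhSO2Na and I2 (NaHCO3, MeCN/H2O, rt).
   - The sulfonyl radical (or sulfonyl iodide) formed in situ adds to the enone α-carbon of the enol ether double bond, and the resulting α-oxy radical is oxidised and loses a proton. This is the pattern known for sulfinate C–H sulfonylation of glycals and enaminones.

**Further compounds**
F1 | step 8 | (S)-2-(3,4-dimethoxyphenyl)-5-(phenylthio)-2,3-dihydro-4H-pyran-4-one | COc1ccc([C@@H]2CC(=O)C(Sc3ccccc3)=CO2)cc1OC
F2 | step 8 | (2S)-2-(3,4-dimethoxyphenyl)-5-(phenylsulfinyl)-2,3-dihydro-4H-pyran-4-one (either configuration at sulfur) | COc1ccc([C@@H]2CC(=O)C(S(=O)c3ccccc3)=CO2)cc1OC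
F3 | step 8 | (2S)-6-(benzyloxy)-2-(3,4-dimethoxyphenyl)-5,7-dimethoxy-4a-(phenylsulfinyl)-5-(trimethylsilyloxy)-2,3,4a,5,8,8a-hexahydro-4H-chromen-4-one (cis ring fusion, not isolated) | COc1ccc([C@@H]2CC(=O)C3(S(=O)c4ccccc4)C(CC(OC)=C(OCc4ccccc4)C3(OC)O[Si](C)(C)C)O2)cc1OC
F4 | step 9 | (2S,4S)-6-(benzyloxy)-2-(3,4-dimethoxyphenyl)-7-methoxychromane-4,5-diol | COc1ccc([C@@H]2C[C@H](O)c3c(cc(OC)c(OCc4ccccc4)c3O)O2)cc1OC
F5 | step 9 | (2S,4S)-6-(benzyloxy)-2-(3,4-dimethoxyphenyl)-5,7-dimethoxychroman-4-ol | COc1ccc([C@@H]2C[C@H](O)c3c(cc(OC)c(OCc4ccccc4)c3OC)O2)cc1OC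
F0 | step 3 | none | none
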